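**Retrosynthetic overview**
1. The last C–C bond is C3–C1' (lactone α-carbon to the dienyl chain), made by a new nickel-catalysed reductive coupling of an α-bromolactone with a dienyl iodide (fragment B); desilylation then gives the target.
2. The α-bromolactone comes from enolate bromination of a lactone made by Suzuki union of an iodovinyl lactone (fragment A) with an (R)-alkenylboronate (fragment C).
3. Fragment A: the only ring, the γ-lactone, is closed early by oxidative lactonisation of a 1,4-diol obtained by Brown anti-crotylation and hydroboration of (E)-3-iodo-2-methylacrolein (from propargyl alcohol).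
4. Fragment B: Evans syn-aldol on (2E,4E)-5-iodo-4-methylpenta-2,4-dienal, then Weinreb amide, silyl ether and MeMgBr.
5. Fragment C: (S)-3-bromo-2-methylpropan-1-ol to (R)-2-methylhexanal to the E-alkenylboronate.

Assumption: the lactone is numbered O1, C2 (C=O), C3, C4, C5 and primes mark the C3 side chain; (2E)-pent-2-en-4-yn-1-ol and (2S)-3-bromo-2-methylpropan-1-ol are taken as catalogue compounds; the α-bromolactone is used as its C3 epimer mixture.

**Route**

Step 1
Reactants: 1 prop-2-yn-1-ol
Product: 3 (2E)-3-iodo-2-methylprop-2-en-1-ol, via alkenylalane 2 (not isolated)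
Conditions: Me3Al (3 equiv), Cp2ZrCl2 (0.25 equiv), CH2Cl2, 0 °C to rt; then I2, THF, −30 to 0 °C; aq. K2CO3
Reagents that add atoms: trimethylaluminium C[Al](C)C; iodine II
Why: Zirconium-catalysed methylalumination (Negishi carboalumination) adds CH3 and Al syn across the alkyne with Al at the terminus, and iodinolysis of the C–Al bond with retention gives only the E vinyl iodide.

Step 2
Reactants: 3 (2E)-3-iodo-2-methylprop-2-en-1-ol
Product: 4 (2E)-3-iodo-2-methylprop-2-enal
Conditions: MnO2 (15 equiv), CH2Cl2, rt, dark; used directly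
Reagents that add atoms: none
Why: MnO2 oxidises the allylic alcohol selectively to the enal without touching the vinyl iodide or the alkene geometry (allylic alcohol oxidation).

Step 3
Reactants: 4 (2E)-3-iodo-2-methylprop-2-enal
Product: 6 (1E,3S,4S)-1-iodo-2,4-dimethylhexa-1,5-dien-3-ol, via borinate ester 5 (not isolated)
Conditions: trans-2-butene, KOtBu, n-BuLi, THF, −78 to −45 °C; (−)-Ipc2BOMe (from (+)-α-pinene), −78 °C; BF3·OEt2; then 4, −78 °C; NaOH, H2O2, rt
Reagents that add atoms: trans-but-2-ene C/C=C/C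
Why: Brown asymmetric crotylboration through a chair six-membered transition state, in which the E-crotyl geometry gives the anti relationship and the isopinocampheyl groups from (+)-α-pinene direct attack to the Si face of the aldehyde, setting C3 and C4 as S,S (the future lactone C5 and C4).

Step 4
Reactants: 6 (1E,3S,4S)-1-iodo-2,4-dimethylhexa-1,5-dien-3-ol
Product: 8 (3S,4S,5E)-6-iodo-3,5-dimethylhex-5-ene-1,4-diol, via alkylborane 7 (not isolated)
Conditions: 9-BBN (2.5 equiv), THF, 0 °C to rt; then NaOH, H2O2, 0 °C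
Reagents that add atoms: hydrogen peroxide OO
Why: 9-BBN hydroborates the monosubstituted terminal alkene anti-Markovnikov far faster than the trisubstituted iodoalkene, and oxidation of the C–B bond gives the primary alcohol without touching a stereocentre (hydroboration–oxidation).

Step 5
Reactants: 8 (3S,4S,5E)-6-iodo-3,5-dimethylhex-5-ene-1,4-diol
Product: 10 (4S,5S)-5-[(1E)-1-iodoprop-1-en-2-yl]-4-methyloxolan-2-one, via lactol 9 (not isolated)
Conditions: TEMPO (0.2 equiv), PhI(OAc)2 (3 equiv), CH2Cl2, rt
Reagents that add atoms: none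
Why: TEMPO/PhI(OAc)2 oxidises the primary alcohol selectively to the aldehyde, which closes onto the C4 hydroxyl as lactol 9 and is oxidised again to the γ-lactone (oxidative lactonisation), closing the only ring with the trans 4,5-relationship already in place.

Step 6
Reactants: 11 (2S)-3-bromo-2-methylpropan-1-ol
Product: 13 (2R)-2-methylhexan-1-ol, via magnesium alkoxide 12 (not isolated)
Conditions: n-PrMgBr (3 equiv), Li2CuCl4 (5 mol%), THF, −78 °C to rt; then H2O
Reagents that add atoms: propylmagnesium bromide CCC[Mg]Br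
Why: Copper-catalysed cross-coupling of a Grignard reagent with a primary alkyl bromide (Kochi-type coupling) tolerates the alcohol as its magnesium alkoxide, and the stereocentre is not involved (its descriptor changes from S to R only because the CIP priorities change).

Step 7
Reactants: 13 (2R)-2-methylhexan-1-ol
Product: 14 (2R)-2-methylhexanal
Conditions: TEMPO (0.1 equiv), PhI(OAc)2 (1.1 equiv), CH2Cl2, 0 °C to rt; used directly
Reagents that add atoms: none
Why: TEMPO/PhI(OAc)2 oxidation stops at the aldehyde under neutral, non-epimerising conditions, so the α-stereocentre is preserved (alcohol oxidation).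

Step 8
Reactants: 14 (2R)-2-methylhexanal
Product: 15 4,4,5,5-tetramethyl-2-[(1E,3R)-3-methylhept-1-en-1-yl]-1,3,2-dioxaborolane
Conditions: Cl2CHBpin (2 equiv), CrCl2 (8 equiv), LiI (4 equiv), THF, rt
Reagents that add atoms: 2-(dichloromethyl)-4,4,5,5-tetramethyl-1,3,2-dioxaborolane ClC(Cl)B1OC(C)(C)C(C)(C)O1
Why: Takai–Utimoto boron olefination, in which a geminal dichromium species from the dihalomethylboronate adds to the aldehyde and eliminates to give the E-alkenylboronate selectively under non-basic conditions that do not epimerise the α-stereocentre.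

Step 9
Reactants: 10 (4S,5S)-5-[(1E)-1-iodoprop-1-en-2-yl]-4-methyloxolan-2-one; 15 4,4,5,5-tetramethyl-2-[(1E,3R)-3-methylhept-1-en-1-yl]-1,3,2-dioxaborolane
Product: 16 (4S,5S)-4-methyl-5-[(2E,4E,6R)-6-methyldeca-2,4-dien-2-yl]oxolan-2-one
Conditions: Pd(dppf)Cl2 (5 mol%), AsPh3 (10 mol%), Cs2CO3 (2.5 equiv), DMF/H2O, rt, dark
Reagents that add atoms: none
Why: Suzuki–Miyaura coupling of a vinyl iodide with an E-alkenylboronate proceeds with retention at both alkenes to give the E,E-diene, and room temperature with a weak base keeps the lactone and its allylic C–O bond intact.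

Step 10
Reactants: 16 (4S,5S)-4-methyl-5-[(2E,4E,6R)-6-methyldeca-2,4-dien-2-yl]oxolan-2-one
Product: 18 (3S,4R,5S)-3-bromo-4-methyl-5-[(2E,4E,6R)-6-methyldeca-2,4-dien-2-yl]oxolan-2-one, via lithium enolate 17 (not isolated)
Conditions: LiN(iPr)2 (1.1 equiv), THF, −78 °C; cannulate into BrCCl2CCl2Br (1.5 equiv), THF, −78 °C; AcOH quench
Reagents that add atoms: 1,2-dibromo-1,1,2,2-tetrachloroethane BrC(Cl)(Cl)C(Cl)(Cl)Br
Why: Kinetic deprotonation gives lactone enolate 17, which takes up electrophilic bromine mainly anti to the C4 methyl group (enolate α-halogenation), and the C3 configuration does not matter because step 17 is stereoconvergent.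

Step 11
Reactants: 19 (2E)-pent-2-en-4-yn-1-ol
Product: 21 (2E,4E)-5-iodo-4-methylpenta-2,4-dien-1-ol, via dienylalane 20 (not isolated)
Conditions: Me3Al (3 equiv), Cp2ZrCl2 (0.3 equiv), CH2Cl2, 0 °C to rt; then I2, THF, −30 to 0 °C; aq. K2CO3
Reagents that add atoms: trimethylaluminium C[Al](C)C; iodine II
Why: Negishi carboalumination of the terminal alkyne of the enyne is syn and places Al at the terminus, and iodinolysis with retention gives the 4E iodide while the existing 2E alkene is untouched.

Step 12
Reactants: 21 (2E,4E)-5-iodo-4-methylpenta-2,4-dien-1-ol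
Product: 22 (2E,4E)-5-iodo-4-methylpenta-2,4-dienal
Conditions: MnO2 (15 equiv), CH2Cl2, rt, dark
Reagents that add atoms: none
Why: MnO2 oxidises the dienylic primary alcohol to the dienal without isomerising the diene (allylic alcohol oxidation).

Step 13
Reactants: 22 (2E,4E)-5-iodo-4-methylpenta-2,4-dienal; 23 (4R)-4-benzyl-3-propanoyl-1,3-oxazolidin-2-one
Product: 26 (4R)-4-benzyl-3-[(2R,3S,4E,6E)-3-hydroxy-7-iodo-2,6-dimethylhepta-4,6-dienoyl]-1,3-oxazolidin-2-one, via boron enolate 24 (not isolated), via boron aldolate 25 (not isolated)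
Conditions: 23, Bu2BOTf (1.2 equiv), Et3N (1.4 equiv), CH2Cl2, −78 to 0 °C; then 22, −78 to 0 °C; pH 7 buffer, MeOH, H2O2, 0 °C
Reagents that add atoms: none
Why: Evans syn-aldol, in which the Z boron enolate reacts through a Zimmerman–Traxler chair with the aldehyde approaching the face opposite the benzyl group of the R auxiliary, setting 2R,3S (syn).

Step 14
Reactants: 26 (4R)-4-benzyl-3-[(2R,3S,4E,6E)-3-hydroxy-7-iodo-2,6-dimethylhepta-4,6-dienoyl]-1,3-oxazolidin-2-one
Product: 27 (2R,3S,4E,6E)-3-hydroxy-7-iodo-N-methoxy-N,2,6-trimethylhepta-4,6-dienamide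
Conditions: MeNH(OMe)·HCl (3 equiv), Me3Al (3 equiv), CH2Cl2, −15 to 0 °C
Reagents that add atoms: N,O-dimethylhydroxylamine hydrochloride CNOC.Cl
Why: The aluminium amide formed from Me3Al and the amine salt opens the imide at the exocyclic carbonyl, assisted by the free β-hydroxyl, and releases the auxiliary without epimerisation (Weinreb transamidation).

Step 15
Reactants: 27 (2R,3S,4E,6E)-3-hydroxy-7-iodo-N-methoxy-N,2,6-trimethylhepta-4,6-dienamide
Product: 28 (2R,3S,4E,6E)-7-iodo-N-methoxy-N,2,6-trimethyl-3-(triethylsilyloxy)hepta-4,6-dienamide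
Conditions: Et3SiCl (1.3 equiv), imidazole (2.5 equiv), DMF, 0 °C to rt
Reagents that add atoms: chlorotriethylsilane CC[Si](Cl)(CC)CC
Why: Silylation of the secondary alcohol blocks retro-aldol and elimination pathways in the organometallic steps that follow (silyl ether protection).

Step 16
Reactants: 28 (2R,3S,4E,6E)-7-iodo-N-methoxy-N,2,6-trimethyl-3-(triethylsilyloxy)hepta-4,6-dienamide
Product: 30 (3R,4S,5E,7E)-8-iodo-3,7-dimethyl-4-(triethylsilyloxy)octa-5,7-dien-2-one, via magnesium chelate 29 (not isolated)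
Conditions: MeMgBr (3 equiv), THF, 0 °C; then H2O (pH 7 buffer)
Reagents that add atoms: methylmagnesium bromide C[Mg]Br
Why: MeMgBr adds once to the Weinreb amide to give the stable chelated tetrahedral intermediate 29, which releases the methyl ketone only on work-up (Weinreb ketone synthesis), so there is no over-addition and no epimerisation at C3.

Step 17
Reactants: 18 (3S,4R,5S)-3-bromo-4-methyl-5-[(2E,4E,6R)-6-methyldeca-2,4-dien-2-yl]oxolan-2-one; 30 (3R,4S,5E,7E)-8-iodo-3,7-dimethyl-4-(triethylsilyloxy)octa-5,7-dien-2-one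
Product: 31 (3S,4S,5S)-3-[(1E,3E,5S,6R)-2,6-dimethyl-7-oxo-5-(triethylsilyloxy)octa-1,3-dien-1-yl]-4-methyl-5-[(2E,4E,6R)-6-methyldeca-2,4-dien-2-yl]oxolan-2-one
Conditions: NiBr2(dme) (10 mol%), 4,4'-di-tert-butyl-2,2'-bipyridine (12 mol%), Mn powder (3 equiv), NaI (25 mol%), DMA, 5 °C to rt; 18 (1.3 equiv) added over 2 h
Reagents that add atoms: none
Why: Proposed new method: a nickel-catalysed, diastereoconvergent reductive cross-electrophile coupling of an α-bromo-γ-butyrolactone with a 2-methyl-1,3-dienyl iodide, in which zerovalent nickel (from NiBr2(dme), the bipyridine and Mn) inserts into the C–I bond of 30 with retention of alkene geometry, the resulting dienyl nickel halide (divalent nickel) captures the planar C3 lactonyl radical formed from either epimer of 18 by bromine-atom abstraction by monovalent nickel, capture occurs on the ring face anti to the adjacent C4 methyl group, and reductive elimination from trivalent nickel forms the C3–C1' bond with C3 as S (the all-trans lactone, also the thermodynamically preferred isomer), while the base-free medium avoids deprotonation of the new doubly activated C3–H and so avoids epimerisation or migration of the diene into conjugation; the closest known reaction type is the nickel-catalysed reductive coupling of α-halo esters and other activated alkyl halides with aryl or vinyl halides, which has not been shown for α-bromolactones bearing ring stereocentres, for 1,3-dienyl iodides carrying a β-silyloxy ketone, or as a substrate-controlled route to tertiary α-alkenyl lactones.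

Step 18
Reactants: 31 (3S,4S,5S)-3-[(1E,3E,5S,6R)-2,6-dimethyl-7-oxo-5-(triethylsilyloxy)octa-1,3-dien-1-yl]-4-methyl-5-[(2E,4E,6R)-6-methyldeca-2,4-dien-2-yl]oxolan-2-one
Product: 32 (3S,4S,5S)-3-[(1E,3E,5S,6R)-5-hydroxy-2,6-dimethyl-7-oxoocta-1,3-dien-1-yl]-4-methyl-5-[(2E,4E,6R)-6-methyldeca-2,4-dien-2-yl]oxolan-2-one
Conditions: HF·pyridine, pyridine, THF, 0 °C
Reagents that add atoms: none
Why: Buffered HF·pyridine cleaves the allylic triethylsilyl ether under weakly acidic conditions that neither epimerise lactone C3 or the ketone α-centre nor dehydrate the β-hydroxy ketone (silyl ether deprotection).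

**Compound list**

1 | prop-2-yn-1-ol (propargyl alcohol) | C#CCO | starting material
2 | dimethyl[(1E)-3-(dimethylalumanyloxy)-2-methylprop-1-en-1-yl]alumane (Al and new CH3 cis) | C[Al](C)/C=C(\C)CO[Al](C)C | intermediate
3 | (2E)-3-iodo-2-methylprop-2-en-1-ol | OC/C(C)=C/I | intermediate
4 | (2E)-3-iodo-2-methylprop-2-enal | O=C/C(C)=C/I | intermediate
5 | bis(isopinocampheyl)borinic ester of alcohol 6 (isopinocampheyl groups from (+)-α-pinene) | I/C=C(\C)[C@@H](OB([C@@H]1C[C@@H]2C[C@H]([C@H]1C)C2(C)C)[C@@H]1C[C@@H]2C[C@H]([C@H]1C)C2(C)C)[C@@H](C)C=C | intermediate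
6 | (1E,3S,4S)-1-iodo-2,4-dimethylhexa-1,5-dien-3-ol (anti) | I/C=C(\C)[C@@H](O)[C@@H](C)C=C | intermediate
7 | 9-[(3S,4S,5E)-4-hydroxy-6-iodo-3,5-dimethylhex-5-en-1-yl]-9-borabicyclo[3.3.1]nonane | I/C=C(\C)[C@@H](O)[C@@H](C)CCB1C2CCCC1CCC2 | intermediate
8 | (3S,4S,5E)-6-iodo-3,5-dimethylhex-5-ene-1,4-diol | I/C=C(\C)[C@@H](O)[C@@H](C)CCO | intermediate
9 | (4S,5S)-5-[(1E)-1-iodoprop-1-en-2-yl]-4-methyloxolan-2-ol (lactol, anomer mixture) | I/C=C(\C)[C@H]1OC(O)C[C@@H]1C | intermediate
10 | (4S,5S)-5-[(1E)-1-iodoprop-1-en-2-yl]-4-methyloxolan-2-one (4,5-trans) | I/C=C(\C)[C@H]1OC(=O)C[C@@H]1C | intermediate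
11 | (2S)-3-bromo-2-methylpropan-1-ol | OC[C@H](C)CBr | starting material
12 | bromomagnesium (2S)-3-bromo-2-methylpropan-1-olate | Br[Mg]OC[C@H](C)CBr | intermediate
13 | (2R)-2-methylhexan-1-ol | CCCC[C@@H](C)CO | intermediate
14 | (2R)-2-methylhexanal | CCCC[C@@H](C)C=O | intermediate
15 | 4,4,5,5-tetramethyl-2-[(1E,3R)-3-methylhept-1-en-1-yl]-1,3,2-dioxaborolane | CCCC[C@@H](C)/C=C/B1OC(C)(C)C(C)(C)O1 | intermediate
16 | (4S,5S)-4-methyl-5-[(2E,4E,6R)-6-methyldeca-2,4-dien-2-yl]oxolan-2-one | CCCC[C@@H](C)/C=C/C=C(\C)[C@H]1OC(=O)C[C@@H]1C | intermediate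
17 | lithium (4S,5S)-4-methyl-5-[(2E,4E,6R)-6-methyldeca-2,4-dien-2-yl]-4,5-dihydrofuran-2-olate (lithium enolate of 16) | CCCC[C@@H](C)/C=C/C=C(\C)[C@H]1OC([O-])=C[C@@H]1C.[Li+] | intermediate
18 | (3S,4R,5S)-3-bromo-4-methyl-5-[(2E,4E,6R)-6-methyldeca-2,4-dien-2-yl]oxolan-2-one (Br trans to the 4-methyl; the minor 3R epimer is carried along) | CCCC[C@@H](C)/C=C/C=C(\C)[C@H]1OC(=O)[C@@H](Br)[C@@H]1C | intermediate
19 | (2E)-pent-2-en-4-yn-1-ol | C#C/C=C/CO | starting material
20 | dimethyl[(1E,3E)-5-(dimethylalumanyloxy)-2-methylpenta-1,3-dien-1-yl]alumane | C[Al](C)/C=C(C)/C=C/CO[Al](C)C | intermediate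
21 | (2E,4E)-5-iodo-4-methylpenta-2,4-dien-1-ol | I/C=C(C)/C=C/CO | intermediate
22 | (2E,4E)-5-iodo-4-methylpenta-2,4-dienal | I/C=C(C)/C=C/C=O | intermediate
23 | (4R)-4-benzyl-3-propanoyl-1,3-oxazolidin-2-one | CCC(=O)N1[C@H](Cc2ccccc2)COC1=O | starting material
24 | Z dibutylboron enolate of 23 | C/C=C(\OB(CCCC)CCCC)N1[C@H](Cc2ccccc2)COC1=O | intermediate
25 | O-dibutylboryl aldolate of 26 | I/C=C(C)/C=C/[C@H](OB(CCCC)CCCC)[C@@H](C)C(=O)N1[C@H](Cc2ccccc2)COC1=O | intermediate
26 | (4R)-4-benzyl-3-[(2R,3S,4E,6E)-3-hydroxy-7-iodo-2,6-dimethylhepta-4,6-dienoyl]-1,3-oxazolidin-2-one (syn) | I/C=C(C)/C=C/[C@H](O)[C@@H](C)C(=O)N1[C@H](Cc2ccccc2)COC1=O | intermediate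
27 | (2R,3S,4E,6E)-3-hydroxy-7-iodo-N-methoxy-N,2,6-trimethylhepta-4,6-dienamide | I/C=C(C)/C=C/[C@H](O)[C@@H](C)C(=O)N(C)OC | intermediate
28 | (2R,3S,4E,6E)-7-iodo-N-methoxy-N,2,6-trimethyl-3-(triethylsilyloxy)hepta-4,6-dienamide | I/C=C(C)/C=C/[C@H](O[Si](CC)(CC)CC)[C@@H](C)C(=O)N(C)OC | intermediate
29 | bromomagnesium alkoxide of the tetrahedral adduct of MeMgBr with 28 (aminal carbon configuration undefined) | I/C=C(C)/C=C/[C@H](O[Si](CC)(CC)CC)[C@@H](C)C(C)(O[Mg]Br)N(C)OC | intermediate
30 | (3R,4S,5E,7E)-8-iodo-3,7-dimethyl-4-(triethylsilyloxy)octa-5,7-dien-2-one | I/C=C(C)/C=C/[C@H](O[Si](CC)(CC)CC)[C@@H](C)C(C)=O | intermediate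
31 | (3S,4S,5S)-3-[(1E,3E,5S,6R)-2,6-dimethyl-7-oxo-5-(triethylsilyloxy)octa-1,3-dien-1-yl]-4-methyl-5-[(2E,4E,6R)-6-methyldeca-2,4-dien-2-yl]oxolan-2-one | CCCC[C@@H](C)/C=C/C=C(\C)[C@H]1OC(=O)[C@@H](/C=C(C)/C=C/[C@H](O[Si](CC)(CC)CC)[C@@H](C)C(C)=O)[C@@H]1C | intermediate
32 | (3S,4S,5S)-3-[(1E,3E,5S,6R)-5-hydroxy-2,6-dimethyl-7-oxoocta-1,3-dien-1-yl]-4-methyl-5-[(2E,4E,6R)-6-methyldeca-2,4-dien-2-yl]oxolan-2-one (CNP0320265.2) | CCCC[C@@H](C)/C=C/C=C(\C)[C@H]1OC(=O)[C@@H](/C=C(C)/C=C/[C@H](O)[C@@H](C)C(C)=O)[C@@H]1C | target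

**Step count and risk**

Total step count: 18.
Longest linear sequence: 9 steps (steps 1, 2, 3, 4, 5, 9, 10, 17, 18). Fragment C (steps 6–8) and fragment B (steps 11–16) are made in parallel.

Three steps most likely to fail:

Step 17 (the proposed new step). The bromolactone may simply be reduced back to 16 or dimerise, low-valent nickel may open the allylic C5–O bond of the lactone, or selectivity at C3 may be poor. The fallback uses known chemistry and sets out from 18 (with 30). Bromide 18 is treated with Zn dust (activated with Me3SiCl) in THF at 0 °C to give the Reformatsky reagent, the bromozinc enolate of lactone 16 F1. This is coupled with iodide 30 under Pd(PPh3)4 (5 mol%) in THF at 0 °C to rt, the established Negishi-type coupling of zinc ester enolates with vinyl halides at zerovalent palladium. Slow addition of the enolate at low temperature is needed so that coupling outruns Reformatsky addition to the ketone of 30. C–C bond formation again occurs anti to the C4 methyl group, and the fallback comes back to the route at 31.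

Step 9. Zerovalent palladium could ionise the allylic lactone C–O bond of 10 or 16 (ring opening, loss of C5 configuration), and aqueous carbonate could open the lactone. The fallback changes the order of events so that no allylic ester is present during the palladium step. It sets out from 8 (with 15): the diol is coupled with the boronate under the same Pd(dppf)Cl2/AsPh3/Cs2CO3 conditions to give (3S,4S,5E,7E,9R)-3,5,9-trimethyltrideca-5,7-diene-1,4-diol F2. TEMPO/PhI(OAc)2 in CH2Cl2 then oxidises the primary alcohol and closes the lactone, coming back to the route at 16.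

Step 10. Proton exchange between enolate 17 and the more acidic product 18 can give dibromide plus recovered 16, and bromine transfer may be sluggish. The fallback separates enolisation from bromination and sets out from 16. LiN(iPr)2 and Me3SiCl in THF at −78 °C give the trimethylsilyl ketene acetal of lactone 16 F3, which is isolated crude. It is then brominated with N-bromosuccinimide in THF at −78 °C, where the electron-rich ketene acetal reacts far faster than the diene and no basic enolate is present when the product forms. The fallback comes back to the route at 18.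

**Further compounds**

F1 | step 17 | bromozinc enolate of lactone 16 (bromo{[(4S,5S)-4-methyl-5-[(2E,4E,6R)-6-methyldeca-2,4-dien-2-yl]-4,5-dihydrofuran-2-yl]oxy}zinc) | CCCC[C@@H](C)/C=C/C=C(\C)[C@H]1OC(O[Zn]Br)=C[C@@H]1C
F2 | step 9 | (3S,4S,5E,7E,9R)-3,5,9-trimethyltrideca-5,7-diene-1,4-diol | CCCC[C@@H](C)/C=C/C=C(\C)[C@@H](O)[C@@H](C)CCO
F3 | step 10 | trimethylsilyl ketene acetal of lactone 16 (trimethyl{[(4S,5S)-4-methyl-5-[(2E,4E,6R)-6-methyldeca-2,4-dien-2-yl]-4,5-dihydrofuran-2-yl]oxy}silane) | CCCC[C@@H](C)/C=C/C=C(\C)[C@H]1OC(O[Si](C)(C)C)=C[C@@H]1C
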